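A direct plan would acylate 3,5-dimethoxyphenol A1 twice with an oxalyl unit to the keto lactone A2, free the peri hydroxyl to give A3, treat A3 with the deprotonated benzylic sulfonium salt A4 to expand the lactone to flavonol A5, and methylate O3 last.
Its weakest steps would be:
- the ring expansion of A3 to A5: it is an untested reaction type that must attack the lactone and not the ketone carbonyl of a dione carrying a free phenol under two equivalents of strong base, and it is the only step that builds the core;
- the Lewis acid demethylation of A2 to A3: it is a protecting group change that builds nothing, run on an aryl α-keto lactone that opens with water and chloride;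
- the final monomethylation of A5: it asks for O3 against O5 selectivity on the most valuable intermediate, after two steps have already gone into the labile salt A4.

**Retrosynthetic overview**
- Ring A carries the acetate pattern O1–C8a, C5–OH, C7–OMe with only O7 methylated. 4-Methoxy-6-methyl-2H-pyran-2-one holds exactly this in masked form: its ring carbons are C5–C8a, its enol ether is the 7-OMe, its ring oxygen is O1.
- The key disconnections are therefore C4a–C5 in ring A (Claisen condensation) and O1–C2 in ring C (cyclodehydration), both made in one operation on the open chain ring B–C2(=O)–C3H(OMe)–C4(=O)–C4aH2–pyranone.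
- The rings form in the order A, then C, from a precursor that holds neither; ring B is bought as methyl 4-hydroxybenzoate and prenylated first.
- The chain is assembled by two enolate acylations: C4–C4a (pyranone methyl anion with a methoxyacetyl unit, which brings the 3-OMe) and C2–C3 (ketone dianion with the benzoate).
- Every oxygen arrives in its final state, so there is no ether cleavage on a keto lactone, no selective O-methylation at the end, no sulfonium ylide step and no protecting group.

Key step: step 4

Remark on the chemistry: the target has no stereocentre and its only non-aromatic C=C bond carries two methyl groups, so nothing stereochemical has to be set. Compounds 9, 10 and 11 are racemic at the CH(OMe) carbon, which becomes the sp2 carbon C3, and are written as keto tautomers. Flavone numbering is used for the atoms of all intermediates.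

Step 1
Reactants: 1 methyl 4-hydroxybenzoate; 2 prenyl bromide (1-bromo-3-methylbut-2-ene)
Product: 3 methyl 4-(3-methylbut-2-en-1-yloxy)benzoate
Conditions: K2CO3 (1.5 equiv), acetone, reflux
Reagents that add atoms: none
Why: Williamson ether synthesis, in which the phenoxide of 1 displaces bromide at the unhindered CH2 of the primary allylic halide (SN2) and the methyl ester is inert to carbonate.

Step 2
Reactants: 4 4-methoxy-6-methyl-2H-pyran-2-one; 5 N,2-dimethoxy-N-methylacetamide
Product: 7 4-methoxy-6-(3-methoxy-2-oxopropyl)-2H-pyran-2-one, via lithium dienolate 6 (not isolated)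
Conditions: LiN(i-Pr)2 (1.05 equiv), THF, −78 °C; then 5 (1.0 equiv), −78 → −20 °C; 1 M HCl, 0 °C
Reagents that add atoms: none
Why: Weinreb ketone synthesis on a vinylogous ester enolate, in which the hindered amide base removes a proton from the 6-methyl group, the dienolate 6 adds through this carbon to the amide, and the chelated tetrahedral adduct should hold until the acid quench, so that the more acidic product cannot quench 6 and no second addition occurs.

Step 3
Reactants: 7 4-methoxy-6-(3-methoxy-2-oxopropyl)-2H-pyran-2-one; 3 methyl 4-(3-methylbut-2-en-1-yloxy)benzoate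
Product: 9 4-methoxy-6-{3-methoxy-4-[4-(3-methylbut-2-en-1-yloxy)phenyl]-2,4-dioxobutyl}-2H-pyran-2-one, via dilithium dianion 8 (not isolated)
Conditions: LiN(i-Pr)2 (3.1 equiv), THF, −78 → 0 °C; then 3 (1.05 equiv), 0 °C → rt; AcOH, aqueous work-up
Reagents that add atoms: none
Why: Crossed Claisen condensation of a ketone dianion, in which the first equivalent of base removes the doubly activated proton between pyranone and ketone, the second the CH2OMe proton, and the last-formed, more basic α′-carbanion of 8 attacks the non-enolisable ester 3, while the third equivalent drives the condensation by deprotonating the new 1,3-diketone, whose CH(OMe) centre forms racemic and is lost in step 4.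

Step 4
Reactants: 9 4-methoxy-6-{3-methoxy-4-[4-(3-methylbut-2-en-1-yloxy)phenyl]-2,4-dioxobutyl}-2H-pyran-2-one
Product: 12 5-hydroxy-3,7-dimethoxy-2-[4-(3-methylbut-2-en-1-yloxy)phenyl]-4H-chromen-4-one, via open-chain methyl ester 10 (not isolated), via aryl diketone 11 (not isolated)
Conditions: Mg(OMe)2 (3 equiv), MeOH, reflux; then evaporate, AcOH, NaOAc, 100 °C
Reagents that add atoms: none
Why: Methoxide should open the lactone of 9 at C5 to the (2E)-3-methoxyenoate 10, in which the former ring double bond C6=C7 holds the ester cis to the chain, and the magnesium-chelated enolate carbon C4a, flanked by the C8a and C4 carbonyls, then attacks the ester carbon C5 in a Claisen (Dieckmann-type) condensation that, after loss of methoxide and enolisation, gives the 2,6-dihydroxy-4-methoxyphenyl diketone 11; in buffered acetic acid a phenolic oxygen of 11 adds to the aroyl carbonyl C2 and the hemiketal loses water to the 4-pyranone. The closest known reaction types are the Mg(OMe)2-induced Claisen recyclisation of 6-(2-oxoalkyl)-4-methoxypyran-2-ones to 2-acyl-5-methoxyresorcinols, the laboratory counterpart of the chalcone-type fold of a polyketide, and the cyclodehydration of o-hydroxyaryl 1,3-diketones that ends the Baker–Venkataraman flavone synthesis. Ring A closes 6-exo-trig at the ester carbonyl (C4a–C5 bond), and ring C closes 6-exo-trig at the C2 carbonyl (O1–C2 bond) followed by elimination of water. No stereocentre is created, and the racemic CH(OMe) carbon of 9 becomes the sp2 carbon C3. The step needs the Claisen mode and not an aldol mode (enoate carbon C6 onto the C4 carbonyl, or C8 onto the aryl ketone C2): magnesium binds the C8a, C4 and C2 oxygens as one chelated polyenolate, which fixes C4a as the nucleophilic carbon and deactivates the ketones as acceptors, so that the unchelated ester is the only electrophile within reach of a six-membered transition state. The two ortho oxygens of 11 are homotopic, so closure through either gives 12 and the other becomes the chelated 5-OH, while the 7-OMe is the enol ether of the pyranone and was never a free hydroxyl.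

**Compound list**
1 | methyl 4-hydroxybenzoate | COC(=O)c1ccc(O)cc1 | starting material
2 | prenyl bromide (1-bromo-3-methylbut-2-ene) | CC(C)=CCBr | starting material
3 | methyl 4-(3-methylbut-2-en-1-yloxy)benzoate | COC(=O)c1ccc(OCC=C(C)C)cc1 | intermediate
4 | 4-methoxy-6-methyl-2H-pyran-2-one | COC1=CC(=O)OC(C)=C1 | starting material
5 | N,2-dimethoxy-N-methylacetamide | COCC(=O)N(C)OC | starting material
6 | [(4-methoxy-2-oxo-2H-pyran-6-yl)methyl]lithium (lithium dienolate of 4) | [Li]CC1=CC(OC)=CC(=O)O1 | intermediate
7 | 4-methoxy-6-(3-methoxy-2-oxopropyl)-2H-pyran-2-one | COCC(=O)CC1=CC(OC)=CC(=O)O1 | intermediate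
8 | dilithium dianion of 7 (deprotonated at C1 and C3 of the oxopropyl chain) | [Li+].[Li+].CO[CH-]C([O-])=CC1=CC(OC)=CC(=O)O1 | intermediate
9 | 4-methoxy-6-{3-methoxy-4-[4-(3-methylbut-2-en-1-yloxy)phenyl]-2,4-dioxobutyl}-2H-pyran-2-one (racemic) | COC(C(=O)CC1=CC(OC)=CC(=O)O1)C(=O)c1ccc(OCC=C(C)C)cc1 | intermediate
10 | methyl (2E)-3,8-dimethoxy-9-[4-(3-methylbut-2-en-1-yloxy)phenyl]-5,7,9-trioxonon-2-enoate (racemic, keto form) | COC(=O)/C=C(/OC)CC(=O)CC(=O)C(OC)C(=O)c1ccc(OCC=C(C)C)cc1 | intermediate
11 | 1-(2,6-dihydroxy-4-methoxyphenyl)-2-methoxy-3-[4-(3-methylbut-2-en-1-yloxy)phenyl]propane-1,3-dione (racemic) | COc1cc(O)c(C(=O)C(OC)C(=O)c2ccc(OCC=C(C)C)cc2)c(O)c1 | intermediate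
12 | 5-hydroxy-3,7-dimethoxy-2-[4-(3-methylbut-2-en-1-yloxy)phenyl]-4H-chromen-4-one | COc1cc(O)c2c(=O)c(OC)c(-c3ccc(OCC=C(C)C)cc3)oc2c1 | target

Total step count: 4. Longest linear sequence: 3 (steps 2, 3 and 4).

**Steps most likely to fail**

Step 4. The opened chain may fold by an aldol mode in place of the Claisen mode, the diketone enolate oxygen may add to the pyranone before the lactone opens, or methoxide may cleave the α-methoxy 1,3-diketone by a retro-Claisen reaction. The fallback sets out from 7 and builds the rings in two stages. Mg(OMe)2 in refluxing MeOH would fold the shorter chain of 7, which has no aryl ketone and hence no second aldol mode and no cleavable diketone, to 1-(2,6-dihydroxy-4-methoxyphenyl)-2-methoxyethan-1-one F1. A crossed Claisen condensation of the lithium polyanion of F1 (LiN(SiMe3)2, 4 equiv, THF, −78 → 0 °C) with ester 3 would then give the diketone, and the route is rejoined at 11, which AcOH and NaOAc at 100 °C would close to 12.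

Step 3. Acylation of the dianion by the electron-rich ester may be slow, so that proton transfer from the product and self-condensation overtake it. The fallback sets out from 7 and replaces the acylation by an aldol addition and an oxidation. 4-Hydroxybenzaldehyde F2 (purchased) and 2 would give 4-(3-methylbut-2-en-1-yloxy)benzaldehyde F3 under the conditions of step 1. The dianion 8 would add at −78 °C to this far more electrophilic aldehyde to give 6-{4-hydroxy-3-methoxy-4-[4-(3-methylbut-2-en-1-yloxy)phenyl]-2-oxobutyl}-4-methoxy-2H-pyran-2-one F4 as a mixture of diastereomers. Dess–Martin periodinane in CH2Cl2 would oxidise the benzylic alcohol of F4, and the route is rejoined at 9.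

Step 2. Ring metalation at C6 or C8 of 4 may compete with deprotonation of the methyl group, or the tetrahedral adduct may collapse early so that the ketone quenches the dienolate. The fallback sets out from 5 and uses 4-hydroxy-6-methyl-2H-pyran-2-one F5 (triacetic acid lactone, purchased) in place of 4. In its dianion (LiN(i-Pr)2, 2.1 equiv, THF, −78 → 0 °C) the 4-oxide shields the ring and the methyl carbanion is the only basic carbon; acylation by 5 would give 4-hydroxy-6-(3-methoxy-2-oxopropyl)-2H-pyran-2-one F6. Me2SO4 and K2CO3 in acetone would methylate the acidic 4-hydroxyl of F6, and the route is rejoined at 7.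

**Further compounds**
F1 | step 4 | 1-(2,6-dihydroxy-4-methoxyphenyl)-2-methoxyethan-1-one | COCC(=O)c1c(O)cc(OC)cc1O
F2 | step 3 | 4-hydroxybenzaldehyde (purchased) | O=Cc1ccc(O)cc1
F3 | step 3 | 4-(3-methylbut-2-en-1-yloxy)benzaldehyde | CC(C)=CCOc1ccc(C=O)cc1
F4 | step 3 | 6-{4-hydroxy-3-methoxy-4-[4-(3-methylbut-2-en-1-yloxy)phenyl]-2-oxobutyl}-4-methoxy-2H-pyran-2-one (mixture of diastereomers) | COC(C(=O)CC1=CC(OC)=CC(=O)O1)C(O)c1ccc(OCC=C(C)C)cc1
F5 | step 2 | 4-hydroxy-6-methyl-2H-pyran-2-one (purchased) | CC1=CC(O)=CC(=O)O1
F6 | step 2 | 4-hydroxy-6-(3-methoxy-2-oxopropyl)-2H-pyran-2-one | COCC(=O)CC1=CC(O)=CC(=O)O1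
A1 | direct plan | 3,5-dimethoxyphenol | COc1cc(O)cc(OC)c1
A2 | direct plan | 4,6-dimethoxy-1-benzofuran-2,3-dione | COc1cc(OC)c2C(=O)C(=O)Oc2c1
A3 | direct plan | 4-hydroxy-6-methoxy-1-benzofuran-2,3-dione | COc1cc(O)c2C(=O)C(=O)Oc2c1
A4 | direct plan | 1-{[4-(3-methylbut-2-en-1-yloxy)phenyl]methyl}thiolan-1-ium tetrafluoroborate | CC(C)=CCOc1ccc(C[S+]2CCCC2)cc1.F[B-](F)(F)F
A5 | direct plan | 3,5-dihydroxy-7-methoxy-2-[4-(3-methylbut-2-en-1-yloxy)phenyl]-4H-chromen-4-one | COc1cc(O)c2c(=O)c(O)c(-c3ccc(OCC=C(C)C)cc3)oc2c1
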